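**Retrosynthetic overview**

1. Target ⇐ one hydrogenation (quinone to hydroquinone, three O-benzyl to OH) ⇐ 7-methoxyflavone-5,8-quinone ⇐ oxidative demethylation of the para-related 5-OMe/8-OMe pair ⇐ 3-O-methylation of a 5,7,8-trimethoxyflavonol.
2. Flavonol ⇐ Algar–Flynn–Oyamada oxidative cyclisation of a 2'-hydroxychalcone, which makes O1–C2 and C3–O together and closes ring C.
3. Chalcone ⇐ Claisen–Schmidt condensation of 2-hydroxy-3,4,6-trimethoxyacetophenone (from Friedel–Crafts acetylation with ortho-demethylation of 1,2,3,5-tetramethoxybenzene) with 3,4,5-tris(benzyloxy)benzaldehyde.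
4. Feature carrying the strategy: in ring C, C2 bears ring B and the adjacent C3 bears oxygen (the 3-OMe), between the O1–C2 ether bond and the C4 carbonyl. This is the pattern left when the C8a phenoxide of a chalcone closes on the beta carbon while the alpha carbon is oxygenated.
5. Ring order: rings A and B are bought as arenes; ring C is the only ring built (step 3).

Key step: step 3

Remark: compounds 7 and F2 are racemic and are drawn as one enantiomer only to show relative configuration; the target has no stereocentre.

**Route**

Step 1
Reactants: 1 1,2,3,5-tetramethoxybenzene; 2 acetyl chloride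
Product: 4 2-hydroxy-3,4,6-trimethoxyacetophenone, via 2,3,4,6-tetramethoxyacetophenone 3 (not isolated)
Conditions: AlCl3 (3 equiv), Et2O, 0 °C to reflux; then cold 1 M HCl
Reagents that add atoms: none
Why: Friedel–Crafts acylation can only take place at the two equivalent free ring positions, and the AlCl3 held on the new ketone then cleaves one ortho O–Me bond, selectively that of the methoxy group squeezed between the acetyl group and the 3-methoxy group (twisted out of conjugation, hence the more Lewis-basic and more strained one), to give the hydrogen-bonded ortho-hydroxyketone.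

Step 2
Reactants: 4 2-hydroxy-3,4,6-trimethoxyacetophenone; 5 3,4,5-tris(benzyloxy)benzaldehyde
Product: 6 (E)-1-(2-hydroxy-3,4,6-trimethoxyphenyl)-3-[3,4,5-tris(benzyloxy)phenyl]prop-2-en-1-one
Conditions: KOH (50% aq), EtOH/THF, rt
Reagents that add atoms: none
Why: Claisen–Schmidt aldol condensation, in which the ketone enolate adds to the non-enolisable aldehyde and E1cB loss of water gives the conjugated enone with E geometry under thermodynamic control, the phenoxide keeping the product open as the chalcone in base.

Step 3
Reactants: 6 (E)-1-(2-hydroxy-3,4,6-trimethoxyphenyl)-3-[3,4,5-tris(benzyloxy)phenyl]prop-2-en-1-one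
Product: 8 3-hydroxy-5,7,8-trimethoxy-2-[3,4,5-tris(benzyloxy)phenyl]-4H-chromen-4-one, via trans-dihydroflavonol 7 (not isolated)
Conditions: 30% aq H2O2 (excess), 2 M aq NaOH, MeOH/THF, 0 °C to rt; then dilute HCl
Reagents that add atoms: hydrogen peroxide, OO
Why: Algar–Flynn–Oyamada reaction: in alkaline H2O2 the 2'-phenoxide of 6 adds to the beta carbon of the enone while the alpha carbon takes up oxygen from the peroxide (attack of the forming enolate on H2O2, or equivalently Weitz–Scheffer epoxidation followed by opening of the epoxide at its benzylic carbon), giving the trans-dihydroflavonol 7, which the excess alkaline peroxide dehydrogenates across C2–C3 to the flavonol 8. Ring C closes in a 6-endo-trig oxa-Michael mode (6-exo-tet if the epoxide is the intermediate), forming O1–C2, and the C3–O bond is made in the same operation. The two stereocentres of 7 are transient (trans by the diequatorial preference of the equilibrating flavanone) and are erased when the pyranone is formed, so none needs control. The selectivity required is six-membered closure at the beta carbon over five-membered closure at the alpha carbon, which would give the aurone and which the 6'-methoxy group encourages by twisting the carbonyl out of plane. It is secured by the tris(benzyloxy)phenyl ring, whose 4-benzyloxy oxygen stabilises positive character at the benzylic beta carbon, and by working cold with a large excess of H2O2 so that oxygen transfer outruns the aurone pathway.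

Step 4
Reactants: 8 3-hydroxy-5,7,8-trimethoxy-2-[3,4,5-tris(benzyloxy)phenyl]-4H-chromen-4-one
Product: 9 3,5,7,8-tetramethoxy-2-[3,4,5-tris(benzyloxy)phenyl]-4H-chromen-4-one
Conditions: MeI, K2CO3, acetone, reflux
Reagents that add atoms: iodomethane, CI
Why: Williamson O-methylation of the acidic enolic 3-hydroxyl, the only free OH in the molecule.

Step 5
Reactants: 9 3,5,7,8-tetramethoxy-2-[3,4,5-tris(benzyloxy)phenyl]-4H-chromen-4-one
Product: 10 3,7-dimethoxy-2-[3,4,5-tris(benzyloxy)phenyl]-4H-chromene-4,5,8-trione
Conditions: (NH4)2Ce(NO3)6 (2.5 equiv), MeCN/H2O, 0 °C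
Reagents that add atoms: water, O
Why: oxidative demethylation of a para-dimethoxyarene to the para-quinone by tetravalent cerium (two single-electron oxidations, water attacking the ipso carbons C5 and C8 and methanol leaving), which should be selective because only ring A holds two methoxy groups in a para relation, whereas ring B has its para position blocked by C2 and is deactivated by conjugation with the pyranone, and plain benzyl ethers tolerate brief exposure at 0 °C.

Step 6
Reactants: 10 3,7-dimethoxy-2-[3,4,5-tris(benzyloxy)phenyl]-4H-chromene-4,5,8-trione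
Product: 12 5,8-dihydroxy-3,7-dimethoxy-2-(3,4,5-trihydroxyphenyl)-4H-chromen-4-one (the target), via hydroquinone tribenzyl ether 11 (not isolated)
Conditions: H2 (1 atm), 10% Pd/C, THF/MeOH, rt; filtration under argon
Reagents that add atoms: none
Why: catalytic hydrogenation reduces the quinone at once to the 5,8-hydroquinone and then hydrogenolyses the three aryl benzyl ethers, while the aryl methyl ethers and the tetrasubstituted C2=C3 bond of the vinylogous ester should be inert at atmospheric pressure.

**Compound list**

1 | 1,2,3,5-tetramethoxybenzene | COc1cc(OC)c(OC)c(OC)c1 | starting material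
2 | acetyl chloride | CC(=O)Cl | starting material
3 | 2,3,4,6-tetramethoxyacetophenone (formed in the flask) | CC(=O)c1c(OC)cc(OC)c(OC)c1OC | intermediate
4 | 2-hydroxy-3,4,6-trimethoxyacetophenone | CC(=O)c1c(OC)cc(OC)c(OC)c1O | intermediate
5 | 3,4,5-tris(benzyloxy)benzaldehyde | O=Cc1cc(OCc2ccccc2)c(OCc2ccccc2)c(OCc2ccccc2)c1 | starting material
6 | (E)-1-(2-hydroxy-3,4,6-trimethoxyphenyl)-3-[3,4,5-tris(benzyloxy)phenyl]prop-2-en-1-one | COc1cc(OC)c(C(=O)/C=C/c2cc(OCc3ccccc3)c(OCc3ccccc3)c(OCc3ccccc3)c2)c(O)c1OC | intermediate
7 | rac-(2R,3R)-3-hydroxy-5,7,8-trimethoxy-2-[3,4,5-tris(benzyloxy)phenyl]chroman-4-one (trans-dihydroflavonol, formed in the flask) | COc1cc(OC)c2c(c1OC)O[C@H](c1cc(OCc3ccccc3)c(OCc3ccccc3)c(OCc3ccccc3)c1)[C@@H](O)C2=O | intermediate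
8 | 3-hydroxy-5,7,8-trimethoxy-2-[3,4,5-tris(benzyloxy)phenyl]-4H-chromen-4-one | COc1cc(OC)c2c(=O)c(O)c(-c3cc(OCc4ccccc4)c(OCc4ccccc4)c(OCc4ccccc4)c3)oc2c1OC | intermediate
9 | 3,5,7,8-tetramethoxy-2-[3,4,5-tris(benzyloxy)phenyl]-4H-chromen-4-one | COc1cc(OC)c2c(=O)c(OC)c(-c3cc(OCc4ccccc4)c(OCc4ccccc4)c(OCc4ccccc4)c3)oc2c1OC | intermediate
10 | 3,7-dimethoxy-2-[3,4,5-tris(benzyloxy)phenyl]-4H-chromene-4,5,8-trione | COC1=CC(=O)C2=C(OC(c3cc(OCc4ccccc4)c(OCc4ccccc4)c(OCc4ccccc4)c3)=C(OC)C2=O)C1=O | intermediate
11 | 5,8-dihydroxy-3,7-dimethoxy-2-[3,4,5-tris(benzyloxy)phenyl]-4H-chromen-4-one (hydroquinone tribenzyl ether, formed in the flask) | COc1cc(O)c2c(=O)c(OC)c(-c3cc(OCc4ccccc4)c(OCc4ccccc4)c(OCc4ccccc4)c3)oc2c1O | intermediate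
12 | 5,8-dihydroxy-3,7-dimethoxy-2-(3,4,5-trihydroxyphenyl)-4H-chromen-4-one (5,8,3',4',5'-pentahydroxy-3,7-dimethoxyflavone) | COc1cc(O)c2c(=O)c(OC)c(-c3cc(O)c(O)c(O)c3)oc2c1O | target

**Step count**

Total steps: 6. Longest linear sequence: 6 steps (1 to 12).

**Steps most likely to fail, with fallbacks**

Step 3 (key step). The phenoxide may close on the alpha carbon in a five-membered mode and give the aurone, a course favoured by the 6'-methoxy group. The fallback separates ring closure from C3 oxygenation and sets out from chalcone 6. Oxidative cyclisation with catalytic I2 in DMSO at about 120 °C (oxa-Michael closure, then iodine-mediated dehydrogenation, a reagent system that leads to flavones) should give 5,7,8-trimethoxy-2-[3,4,5-tris(benzyloxy)phenyl]-4H-chromen-4-one F1. Epoxidation of its C2=C3 bond with dimethyldioxirane in acetone/CH2Cl2 at 0 °C should give the racemic cis-fused 2,3-epoxy-5,7,8-trimethoxy-2-[3,4,5-tris(benzyloxy)phenyl]chroman-4-one F2. Catalytic p-TsOH in CH2Cl2 should open F2 at C2 and, after loss of the C3 proton, deliver flavonol 8, where the route is rejoined.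

Step 5. Single-electron oxidation may be unselective: tetravalent cerium may attack the tris(benzyloxy)phenyl ring or the benzylic CH2 groups, or the reactive quinone may be over-oxidised or hydrated. The fallback makes the oxidation phenol-directed and sets out from 9. AlBr3 in MeCN at 0 °C, chelated between the C4 carbonyl and the peri 5-methoxy oxygen, should cleave that methyl ether selectively and give 5-hydroxy-3,7,8-trimethoxy-2-[3,4,5-tris(benzyloxy)phenyl]-4H-chromen-4-one F3. The para-methoxyphenol unit of F3 is then oxidised with PhI(OAc)2 in MeCN/H2O at 0 °C; this trivalent iodine reagent is a two-electron oxidant that needs a free phenol and so should leave the fully etherified ring B alone. Water adds at C8, methanol leaves, and quinone 10 is reached.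

Step 6. Hydrogenolysis of the flanked central benzyl ether may stall, the C2=C3 bond may be over-reduced, or the electron-rich hydroquinone and pyrogallol units may re-oxidise in air during catalyst removal. The fallback avoids hydrogen and the metal catalyst and sets out from quinone 10. Reduction with aqueous Na2S2O4 in EtOAc/H2O at rt gives the hydroquinone 11, which is isolated here. The three benzyl groups are then removed with BCl3 and pentamethylbenzene in CH2Cl2 at −78 °C (Friedel–Crafts transfer of benzyl cations to the scavenger, methyl ethers untouched at this temperature), followed by a methanol quench under argon, to arrive at target 12. No compound outside the list arises on this path (F0).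

**Further compounds**

F1 | step 3 | 5,7,8-trimethoxy-2-[3,4,5-tris(benzyloxy)phenyl]-4H-chromen-4-one | COc1cc(OC)c2c(=O)cc(-c3cc(OCc4ccccc4)c(OCc4ccccc4)c(OCc4ccccc4)c3)oc2c1OC
F2 | step 3 | racemic cis-fused 2,3-epoxy-5,7,8-trimethoxy-2-[3,4,5-tris(benzyloxy)phenyl]chroman-4-one (flavone 2,3-oxide) | COc1cc(OC)c2C(=O)[C@H]3O[C@@]3(c3cc(OCc4ccccc4)c(OCc4ccccc4)c(OCc4ccccc4)c3)Oc2c1OC
F3 | step 5 | 5-hydroxy-3,7,8-trimethoxy-2-[3,4,5-tris(benzyloxy)phenyl]-4H-chromen-4-one | COc1cc(O)c2c(=O)c(OC)c(-c3cc(OCc4ccccc4)c(OCc4ccccc4)c(OCc4ccccc4)c3)oc2c1OC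
F0 | step 6 | none | none
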